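The synthesis rests on disconnecting the C4–C4a bond of the dihydropyran ring (ring B) of the chroman. Because O1 on C8a lies para to the acetyl-bearing C6 of the benzene ring (ring A), a 4-O-alkylated phloroacetophenone has two equivalent ortho carbons, the future C4a and C8. A rhodium carbenoid generated from a terminal alpha-diazoketone on the O1–C2 tether substitutes one of them and closes ring B as the chroman-3-one in a single operation, with no regiochemical question. The precursor is 3-[4-acetyl-3,5-bis(benzyloxy)phenoxy]-1-diazo-3-methylbutan-2-one. Enantioselective ketone reduction, hydrogenolysis and a Mannich-type methylene coupling at C8 with the pyranone (ring C) complete the route.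

Key step: step 5

Remark: chroman numbering is used (O1, C2 gem-dimethyl, C3 carbinol, C4, C4a, C5 to C8, C8a); C3 is R by the CIP order OH > C2 > C4 > H.

Remark: the two chelated phenols are carried as benzyl ethers, not methyl ethers. Cleaving two methyl ethers ortho to the acetyl group needs forcing Lewis acid that would endanger the tertiary alkyl aryl ether O1–C2 and the C3 carbinol. Benzyl ethers keep ring A electron-rich for the key step and leave by neutral hydrogenolysis.

Step 1
Reactants: 1 2',4',6'-trihydroxyacetophenone; 2 ethyl 2-bromo-2-methylpropanoate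
Product: 3 ethyl 2-(4-acetyl-3,5-dihydroxyphenoxy)-2-methylpropanoate
Conditions: K2CO3 (1.2 equiv), 2 (1.5 equiv), DMF, 60 °C
Reagents that add atoms: ethyl 2-bromo-2-methylpropanoate CCOC(=O)C(C)(C)Br
Why: Williamson ether synthesis; one equivalent of weak base ionises only the 4-hydroxyl, which is the most acidic and is not hydrogen-bonded to the acetyl carbonyl, so the hindered bromo ester should alkylate that oxygen and leave the two chelated hydroxyls untouched.

Step 2
Reactants: 3 ethyl 2-(4-acetyl-3,5-dihydroxyphenoxy)-2-methylpropanoate; 4 benzyl bromide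
Product: 5 ethyl 2-[4-acetyl-3,5-bis(benzyloxy)phenoxy]-2-methylpropanoate
Conditions: BnBr (2.5 equiv), K2CO3 (3 equiv), n-Bu4NI (cat.), DMF, 70 °C
Reagents that add atoms: benzyl bromide BrCc1ccccc1
Why: Williamson etherification under forcing carbonate/DMF conditions should break the hydrogen bonds to the acetyl group and benzylate both remaining phenols, while the ethyl ester is stable to carbonate.

Step 3
Reactants: 5 ethyl 2-[4-acetyl-3,5-bis(benzyloxy)phenoxy]-2-methylpropanoate
Product: 6 2-[4-acetyl-3,5-bis(benzyloxy)phenoxy]-2-methylpropanoic acid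
Conditions: LiOH·H2O (4 equiv), THF/MeOH/H2O, 50 °C; then 1 M HCl to pH 3
Reagents that add atoms: lithium hydroxide [Li+].[OH-]
Why: Saponification of the hindered ester by acyl–oxygen cleavage; benzyl aryl ethers and the hindered aryl methyl ketone are inert to aqueous hydroxide at this temperature.

Step 4
Reactants: 6 2-[4-acetyl-3,5-bis(benzyloxy)phenoxy]-2-methylpropanoic acid; 7 (trimethylsilyl)diazomethane
Product: 9 3-[4-acetyl-3,5-bis(benzyloxy)phenoxy]-1-diazo-3-methylbutan-2-one, via acid chloride 8 (not isolated)
Conditions: (COCl)2 (1.3 equiv), DMF (cat.), CH2Cl2, 0 °C to rt, evaporate; then TMSCHN2 (2.5 equiv, 2 M in hexanes), THF/MeCN 1:1, 0 °C to rt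
Reagents that add atoms: (trimethylsilyl)diazomethane C[Si](C)(C)C=[N+]=[N-]
Why: Acid chloride formation followed by C-acylation of trimethylsilyldiazomethane (first stage of the Arndt–Eistert sequence) with loss of the silyl group to chloride; the acid chloride has no alpha hydrogen, so no ketene can form, and it is used at once at low temperature so that the electron-rich ring is not acylated.

Step 5
Reactants: 9 3-[4-acetyl-3,5-bis(benzyloxy)phenoxy]-1-diazo-3-methylbutan-2-one
Product: 10 6-acetyl-5,7-bis(benzyloxy)-2,2-dimethylchroman-3-one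
Conditions: Rh2(OAc)4 (1 mol %, divalent rhodium), CH2Cl2, reflux, slow addition of 9 over 2 h, argon
Reagents that add atoms: none
Why: Rh2(OAc)4 should expel N2 from the diazoketone to give an electrophilic rhodium carbenoid whose carbon (future C4) attacks the arene carbon ortho to the ether oxygen (future C4a); the arenium/rhodium enolate zwitterion then rearomatises by hydrogen shift and releases the catalyst. The closest known reaction type is the Rh2(OAc)4-catalysed cyclisation of 1-diazo-3-aryloxypropan-2-ones to chroman-3-ones, an intramolecular carbenoid aromatic substitution. Ring B is closed as a six-membered ring in a 6-endo mode, counting the attacked arene bond C4a–C8a, which ends up inside the new ring. No stereocenter is created. The step needs chemoselectivity for aromatic substitution over Buchner ring expansion to a cycloheptatriene and over carbenoid dimerisation: the attacked carbon has oxygen donors on both ortho carbons and on the para carbon, so the cationic intermediate is well stabilised and rearomatises fast, the gem-dimethyl group holds the carbenoid over the ring, and slow addition keeps the diazo concentration low. Site selectivity needs no control, because the two ortho carbons are related by the mirror plane through the ether-bearing and the acetyl-bearing ring carbons (future C8a and C6).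

Step 6
Reactants: 10 6-acetyl-5,7-bis(benzyloxy)-2,2-dimethylchroman-3-one
Product: 11 1-[(3R)-5,7-bis(benzyloxy)-3-hydroxy-2,2-dimethyl-3,4-dihydro-2H-chromen-6-yl]ethanone
Conditions: (S)-Me-CBS oxazaborolidine [(3aS)-1-methyl-3,3-diphenyltetrahydro-1H,3H-pyrrolo[1,2-c][1,3,2]oxazaborole] (15 mol %), BH3·SMe2 (0.7 equiv), THF, −20 °C, slow addition of 10; MeOH quench
Reagents that add atoms: none
Why: Corey–Bakshi–Shibata reduction; the C3 ketone should bind the catalyst boron anti to the quaternary C2 (large group) and syn to the C4 methylene (small group), so the (S)-catalyst should deliver hydride to the face that gives the 3R alcohol (the same sense as a tert-alkyl methyl ketone giving the R carbinol), while the acetyl ketone flanked by two benzyloxy groups is too hindered to compete at this temperature and borane loading.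

Step 7
Reactants: 11 1-[(3R)-5,7-bis(benzyloxy)-3-hydroxy-2,2-dimethyl-3,4-dihydro-2H-chromen-6-yl]ethanone
Product: 12 1-[(3R)-3,5,7-trihydroxy-2,2-dimethyl-3,4-dihydro-2H-chromen-6-yl]ethanone
Conditions: H2 (1 atm), Pd/C (10 wt %, zerovalent palladium on carbon), EtOAc/MeOH, rt
Reagents that add atoms: none
Why: Hydrogenolysis of the two benzyl aryl ethers; the chelated acetyl group, the tertiary alkyl aryl ether and the non-benzylic C3 carbinol are not cleaved under these neutral conditions, so the C3 configuration is retained.

Step 8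
Reactants: 13 methyl 3-oxopentanoate; 14 N-methoxy-N-methylpropanamide
Product: 15 methyl 4-methyl-3,5-dioxoheptanoate
Conditions: LiN(iPr)2 (2.2 equiv), THF, −78 to 0 °C; then 14, −78 °C to rt; aq. HCl
Reagents that add atoms: N-methoxy-N-methylpropanamide CCC(=O)N(C)OC
Why: Claisen-type gamma-acylation of a beta-keto ester dianion, which reacts at its more basic gamma carbon; the Weinreb amide gives a chelated tetrahedral intermediate, so the acidic diketo ester is released only on work-up and does not quench the dianion (the C4 centre is enolisable and disappears in the next step).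

Step 9
Reactants: 15 methyl 4-methyl-3,5-dioxoheptanoate
Product: 16 6-ethyl-4-hydroxy-5-methyl-2H-pyran-2-one
Conditions: DBU (1.5 equiv), toluene, reflux; aq. HCl work-up
Reagents that add atoms: none
Why: Base-mediated lactonisation of a 3,5-diketo ester; the C5 enol oxygen attacks the ester carbonyl with loss of methanol to give the aromatic-like 4-hydroxy-2-pyranone.

Step 10
Reactants: 12 1-[(3R)-3,5,7-trihydroxy-2,2-dimethyl-3,4-dihydro-2H-chromen-6-yl]ethanone; 17 N,N-dimethylmethyleneiminium iodide (Eschenmoser's salt); 16 6-ethyl-4-hydroxy-5-methyl-2H-pyran-2-one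
Product: 19 3-{[(3R)-6-acetyl-3,5,7-trihydroxy-2,2-dimethyl-3,4-dihydro-2H-chromen-8-yl]methyl}-6-ethyl-4-hydroxy-5-methyl-2H-pyran-2-one (target), via Mannich base 18 (not isolated)
Conditions: 17 (1.0 equiv), MeCN, rt; then 16 (1.2 equiv), NaOAc (1.1 equiv), 70 °C
Reagents that add atoms: N,N-dimethylmethyleneiminium iodide C=[N+](C)C.[I-]; 6-ethyl-4-hydroxy-5-methyl-2H-pyran-2-one CCc1oc(=O)cc(O)c1C
Why: Mannich aminomethylation at C8, the only free and most nucleophilic carbon of ring A, followed by loss of dimethylamine to an ortho-quinone methide (through the C7 oxygen) that is trapped by C3 of the pyranone in a Michael addition; the one-carbon unit sits on the partner that has no second free ring carbon, which should suppress the symmetric methylene-bis-pyranone, and C3 of the chroman is not involved.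

Compound list
1 | 2',4',6'-trihydroxyacetophenone | CC(=O)c1c(O)cc(O)cc1O | starting material
2 | ethyl 2-bromo-2-methylpropanoate | CCOC(=O)C(C)(C)Br | starting material
3 | ethyl 2-(4-acetyl-3,5-dihydroxyphenoxy)-2-methylpropanoate | CCOC(=O)C(C)(C)Oc1cc(O)c(C(C)=O)c(O)c1 | intermediate
4 | benzyl bromide | BrCc1ccccc1 | starting material
5 | ethyl 2-[4-acetyl-3,5-bis(benzyloxy)phenoxy]-2-methylpropanoate | CCOC(=O)C(C)(C)Oc1cc(OCc2ccccc2)c(C(C)=O)c(OCc2ccccc2)c1 | intermediate
6 | 2-[4-acetyl-3,5-bis(benzyloxy)phenoxy]-2-methylpropanoic acid | OC(=O)C(C)(C)Oc1cc(OCc2ccccc2)c(C(C)=O)c(OCc2ccccc2)c1 | intermediate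
7 | (trimethylsilyl)diazomethane | C[Si](C)(C)C=[N+]=[N-] | starting material
8 | 2-[4-acetyl-3,5-bis(benzyloxy)phenoxy]-2-methylpropanoyl chloride | ClC(=O)C(C)(C)Oc1cc(OCc2ccccc2)c(C(C)=O)c(OCc2ccccc2)c1 | intermediate
9 | 3-[4-acetyl-3,5-bis(benzyloxy)phenoxy]-1-diazo-3-methylbutan-2-one | CC(=O)c1c(OCc2ccccc2)cc(OC(C)(C)C(=O)C=[N+]=[N-])cc1OCc1ccccc1 | intermediate
10 | 6-acetyl-5,7-bis(benzyloxy)-2,2-dimethylchroman-3-one | CC(=O)c1c(OCc2ccccc2)cc2OC(C)(C)C(=O)Cc2c1OCc1ccccc1 | intermediate
11 | 1-[(3R)-5,7-bis(benzyloxy)-3-hydroxy-2,2-dimethyl-3,4-dihydro-2H-chromen-6-yl]ethanone | CC(=O)c1c(OCc2ccccc2)cc2OC(C)(C)[C@H](O)Cc2c1OCc1ccccc1 | intermediate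
12 | 1-[(3R)-3,5,7-trihydroxy-2,2-dimethyl-3,4-dihydro-2H-chromen-6-yl]ethanone | CC(=O)c1c(O)cc2OC(C)(C)[C@H](O)Cc2c1O | intermediate
13 | methyl 3-oxopentanoate | CCC(=O)CC(=O)OC | starting material
14 | N-methoxy-N-methylpropanamide | CCC(=O)N(C)OC | starting material
15 | methyl 4-methyl-3,5-dioxoheptanoate (racemic, enolisable) | CCC(=O)C(C)C(=O)CC(=O)OC | intermediate
16 | 6-ethyl-4-hydroxy-5-methyl-2H-pyran-2-one | CCc1oc(=O)cc(O)c1C | intermediate
17 | N,N-dimethylmethyleneiminium iodide | C=[N+](C)C.[I-] | starting material
18 | 1-[(3R)-8-[(dimethylamino)methyl]-3,5,7-trihydroxy-2,2-dimethyl-3,4-dihydro-2H-chromen-6-yl]ethanone | CC(=O)c1c(O)c(CN(C)C)c2OC(C)(C)[C@H](O)Cc2c1O | intermediate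
19 | 3-{[(3R)-6-acetyl-3,5,7-trihydroxy-2,2-dimethyl-3,4-dihydro-2H-chromen-8-yl]methyl}-6-ethyl-4-hydroxy-5-methyl-2H-pyran-2-one | CCc1oc(=O)c(Cc2c(O)c(C(C)=O)c(O)c3c2OC(C)(C)[C@H](O)C3)c(O)c1C | target

Total step count: 10. Longest linear sequence: 8 steps (steps 1 to 7, then step 10); steps 8 and 9 make the pyranone in a two-step side branch.

Steps most likely to fail

Step 5. The carbenoid may be diverted into ring expansion to a cycloheptatriene or into dimerisation, or may attack the doubly flanked ortho carbon too slowly. The fallback sets out from 9 and replaces the carbenoid by an epoxide electrophile. Aqueous HBr in Et2O at 0 °C should convert the diazoketone into 3-[4-acetyl-3,5-bis(benzyloxy)phenoxy]-1-bromo-3-methylbutan-2-one F1. Corey–Bakshi–Shibata reduction with the same (S)-oxazaborolidine and BH3·SMe2 should give (2S)-3-[4-acetyl-3,5-bis(benzyloxy)phenoxy]-1-bromo-3-methylbutan-2-ol F2, the much more electrophilic bromoketone reacting before the acetyl group. K2CO3 in MeOH should close (2R)-2-{2-[4-acetyl-3,5-bis(benzyloxy)phenoxy]propan-2-yl}oxirane F3. An intramolecular Friedel–Crafts epoxide–arene alkylation with AuCl3/AgOTf (trivalent gold, catalytic) in 1,2-dichloroethane should then attack the terminal epoxide carbon in the 6-endo mode, since the internal carbon is neopentyl. The carbinol carbon is not touched in the ring closure, so its configuration is carried over and the fallback comes back to the route at 11.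

Step 10. The methylene unit may exchange between the partners by retro-Michael fragmentation and recombination, giving the symmetric methylene-bis-pyranone, or dimethylamine may be lost too slowly. The fallback sets out from 12 and brings the bridging carbon in at the aldehyde oxidation level, so that no free methylene donor exists. Vilsmeier–Haack formylation (POCl3, DMF, EtOAc, 0 °C to rt, aqueous NaOAc work-up) should give (3R)-6-acetyl-3,5,7-trihydroxy-2,2-dimethyl-3,4-dihydro-2H-chromene-8-carbaldehyde F6. A three-component reductive alkylation of F6 with 16 and diethyl 2,6-dimethyl-1,4-dihydropyridine-3,5-dicarboxylate (Hantzsch ester), catalysed by L-proline in EtOH at rt, should proceed by Knoevenagel condensation and conjugate transfer hydrogenation and come back to the route at 19.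

Step 6. Facial discrimination may be insufficient if the ether oxygen on C2 perturbs binding to the catalyst, or some of the acetyl ketone may be reduced. The fallback sets out from 10 and separates diastereomers in place of asymmetric induction. NaBH4 in MeOH at −20 °C should give racemic 1-[5,7-bis(benzyloxy)-3-hydroxy-2,2-dimethyl-3,4-dihydro-2H-chromen-6-yl]ethanone F4. Acylation with (1S)-(−)-camphanoyl chloride, 4-(dimethylamino)pyridine and pyridine, followed by chromatographic or crystallisation separation, should give (3R)-6-acetyl-5,7-bis(benzyloxy)-2,2-dimethyl-3,4-dihydro-2H-chromen-3-yl (1S,4R)-camphanate F5. Hydrolysis with LiOH in THF/H2O comes back to the route at 11. The unwanted diastereomer can be hydrolysed and oxidised with Dess–Martin periodinane back to 10.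

Further compounds
F1 | step 5 | 3-[4-acetyl-3,5-bis(benzyloxy)phenoxy]-1-bromo-3-methylbutan-2-one | CC(=O)c1c(OCc2ccccc2)cc(OC(C)(C)C(=O)CBr)cc1OCc1ccccc1
F2 | step 5 | (2S)-3-[4-acetyl-3,5-bis(benzyloxy)phenoxy]-1-bromo-3-methylbutan-2-ol | CC(=O)c1c(OCc2ccccc2)cc(OC(C)(C)[C@H](O)CBr)cc1OCc1ccccc1
F3 | step 5 | (2R)-2-{2-[4-acetyl-3,5-bis(benzyloxy)phenoxy]propan-2-yl}oxirane | CC(=O)c1c(OCc2ccccc2)cc(OC(C)(C)[C@H]2CO2)cc1OCc1ccccc1
F4 | step 6 | racemic 1-[5,7-bis(benzyloxy)-3-hydroxy-2,2-dimethyl-3,4-dihydro-2H-chromen-6-yl]ethanone | CC(=O)c1c(OCc2ccccc2)cc2OC(C)(C)C(O)Cc2c1OCc1ccccc1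
F5 | step 6 | (3R)-6-acetyl-5,7-bis(benzyloxy)-2,2-dimethyl-3,4-dihydro-2H-chromen-3-yl (1S,4R)-4,7,7-trimethyl-3-oxo-2-oxabicyclo[2.2.1]heptane-1-carboxylate | CC(=O)c1c(OCc2ccccc2)cc2OC(C)(C)[C@H](OC(=O)[C@@]34CC[C@@](C)(C(=O)O3)C4(C)C)Cc2c1OCc1ccccc1
F6 | step 10 | (3R)-6-acetyl-3,5,7-trihydroxy-2,2-dimethyl-3,4-dihydro-2H-chromene-8-carbaldehyde | CC(=O)c1c(O)c(C=O)c2OC(C)(C)[C@H](O)Cc2c1O
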